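Locants follow flavanone numbering, with A for the 4-methoxyphenyl unit and B for the 4-hydroxyphenyl unit. Everything rests on cutting the C2B–C3B bond of the pyranone ring of unit B. There the oxygen-bearing benzylic carbon C2B (on O1B) meets C3B, the carbon alpha to the C4B ketone, with the aryl group and C3A cis: the imprint of a ketocarbenoid at C3B inserting into a benzylic C–H bond of an ortho aryl benzyl ether. One operation thus closes this ring, completes the biflavanone and sets C2B and C3B. The precursor is benzyl-protected trans-flavanone A bearing at C3A a diazoketone whose aryl ring carries three 4-(benzyloxy)benzyl ethers.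

Key step: step 9

Assumption: the hand of the ligand in step 3 and of the catalyst in step 9 is the one expected to give the drawn configuration; if the parent reaction shows the opposite sense, the mirror-image ligand or catalyst is used without other change.

Step 1
Reactants: 1 2,4,6-trihydroxyacetophenone; 2 benzyl bromide
Product: 3 1-[2,4-bis(benzyloxy)-6-hydroxyphenyl]ethan-1-one
Conditions: BnBr (2.1 equiv in all), K2CO3, DMF, 0 °C to rt
Reagents that add atoms: benzyl bromide (second equivalent), BrCc1ccccc1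
Why: Williamson etherification in which two molecules of benzyl bromide alkylate the 4-OH and one ortho OH while the remaining ortho OH, held in a hydrogen bond to the ketone, resists alkylation at room temperature, so the reaction should stop at the bis-ether.

Step 2
Reactants: 3 1-[2,4-bis(benzyloxy)-6-hydroxyphenyl]ethan-1-one
Product: 5 chromone 5,7-bis(benzyloxy)-4H-chromen-4-one, via enaminone 4 (not isolated)
Conditions: Me2NCH(OMe)2, toluene, 95 °C; then conc. HCl, CH2Cl2, 40 °C
Reagents that add atoms: N,N-dimethylformamide dimethyl acetal, COC(OC)N(C)C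
Why: Enaminone condensation of the methyl ketone with the amide acetal, then acid-promoted addition–elimination of the phenol with loss of dimethylamine, is the standard chromone synthesis and supplies C2A.

Step 3
Reactants: 5 5,7-bis(benzyloxy)-4H-chromen-4-one; 6 4-methoxyphenylboronic acid
Product: 7 flavanone A, (2R)-5,7-bis(benzyloxy)-2-(4-methoxyphenyl)chroman-4-one
Conditions: [Rh(OH)(cod)]2 (monovalent rhodium, cat.), (R)-MeO-F12-BIPHEP [2,2'-bis{bis(3,4,5-trifluorophenyl)phosphino}-6,6'-dimethoxybiphenyl], toluene/H2O 10:1, 25 °C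
Reagents that add atoms: none
Why: Hayashi–Miyaura-type rhodium-catalysed asymmetric 1,4-addition, in which the aryl–rhodium species adds to C2 of the chromone on the face chosen by the electron-poor chiral bisphosphine (setting C2A as R) and water protonates the rhodium enolate under base-free conditions that spare the flavanone from ring opening.

Step 4
Reactants: 1 2,4,6-trihydroxyacetophenone; 8 4-(benzyloxy)benzyl chloride
Product: 9 1-{2,4-bis[(4-benzyloxybenzyl)oxy]-6-hydroxyphenyl}ethan-1-one
Conditions: 8 (2.1 equiv in all), K2CO3, KI (cat.), DMF, rt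
Reagents that add atoms: 4-(benzyloxy)benzyl chloride (second equivalent), ClCc1ccc(OCc2ccccc2)cc1
Why: Williamson etherification that, like step 1, should stop at the bis-ether because the remaining ortho OH is locked in a hydrogen bond to the ketone, while the mild base at room temperature limits C-alkylation of the phloroglucinol ring by the reactive 4-alkoxybenzyl halide.

Step 5
Reactants: 9 1-{2,4-bis[(4-benzyloxybenzyl)oxy]-6-hydroxyphenyl}ethan-1-one; 8 4-(benzyloxy)benzyl chloride
Product: 10 1-{2,4,6-tris[(4-benzyloxybenzyl)oxy]phenyl}ethan-1-one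
Conditions: K2CO3, KI (cat.), DMF, 60 °C
Reagents that add atoms: none
Why: Williamson etherification with iodide catalysis (in situ Finkelstein exchange), in which heat breaks the hydrogen bond of the last phenol so that the third 4-(benzyloxy)benzyl group is installed on oxygen.

Step 6
Reactants: 10 1-{2,4,6-tris[(4-benzyloxybenzyl)oxy]phenyl}ethan-1-one
Product: 12 2-bromo-1-{2,4,6-tris[(4-benzyloxybenzyl)oxy]phenyl}ethan-1-one, via trimethylsilyl enol ether 11 (not isolated)
Conditions: TMSOTf, Et3N, CH2Cl2, 0 °C; then NBS, THF, –78 °C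
Reagents that add atoms: N-bromosuccinimide, O=C1CCC(=O)N1Br
Why: Soft enolisation gives the silyl enol ether, whose electrophilic bromination by NBS should be far faster than bromination of the alkoxy-substituted rings and releases no HBr onto the acid-labile benzylic ethers.

Step 7
Reactants: 7 flavanone A; 12 2-bromo-1-{2,4,6-tris[(4-benzyloxybenzyl)oxy]phenyl}ethan-1-one
Product: 14 (2R,3S)-5,7-bis(benzyloxy)-2-(4-methoxyphenyl)-3-(2-oxo-2-{2,4,6-tris[(4-benzyloxybenzyl)oxy]phenyl}ethyl)chroman-4-one, via lithium enolate of flavanone A 13 (not isolated)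
Conditions: LiN(SiMe3)2, THF, –78 °C; then 12, DMPU, –78 to –40 °C; AcOH quench
Reagents that add atoms: none
Why: Enolate alkylation by SN2 displacement on an alpha-bromo ketone whose hindered carbonyl discourages addition, with the kinetically formed lithium enolate expected to resist retro-oxa-Michael opening at –78 °C and to be attacked opposite the C2A aryl group, which sets C3A as S (trans, also the more stable diequatorial isomer).

Step 8
Reactants: 14 (2R,3S)-5,7-bis(benzyloxy)-2-(4-methoxyphenyl)-3-(2-oxo-2-{2,4,6-tris[(4-benzyloxybenzyl)oxy]phenyl}ethyl)chroman-4-one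
Product: 17 (2R,3S)-5,7-bis(benzyloxy)-3-(1-diazo-2-oxo-2-{2,4,6-tris[(4-benzyloxybenzyl)oxy]phenyl}ethyl)-2-(4-methoxyphenyl)chroman-4-one, via lithium enolate of the diketone 15 (not isolated), via trifluoroacetyl diketone 16 (not isolated)
Conditions: LiN(SiMe3)2, THF, –78 °C; CF3CO2CH2CF3; NH4Cl quench; then MsN3, Et3N, H2O (1 equiv), MeCN, rt
Reagents that add atoms: methanesulfonyl azide, CS(=O)(=O)N=[N+]=[N-]
Why: Danheiser detrifluoroacetylative diazo transfer, in which the C3B methylene (next to a ketone twisted out of conjugation with its doubly ortho-substituted ring) should be deprotonated faster than the hindered methine C3A beside the vinylogous-carbonate-like C4A ketone, Claisen acylation activates it, and the sulfonyl azide then delivers N2 with loss of the trifluoroacetyl group under mild amine base.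

Step 9
Reactants: 17 (2R,3S)-5,7-bis(benzyloxy)-3-(1-diazo-2-oxo-2-{2,4,6-tris[(4-benzyloxybenzyl)oxy]phenyl}ethyl)-2-(4-methoxyphenyl)chroman-4-one
Product: 18 (2R,3S)-5,7-bis(benzyloxy)-3-{(2R,3R)-2-[4-(benzyloxy)phenyl]-5,7-bis[(4-benzyloxybenzyl)oxy]-4-oxochroman-3-yl}-2-(4-methoxyphenyl)chroman-4-one
Conditions: Rh2(S-PTTL)4 (dirhodium tetrakis[N-phthaloyl-(S)-tert-leucinate], divalent rhodium, 2 mol %), toluene, 4 Å MS, slow addition of 17, –60 to –20 °C
Reagents that add atoms: none
Why: The dirhodium carboxylate expels N2 from C3B to give an electrophilic rhodium ketocarbenoid, which inserts through a three-centre, hydride-transfer-like transition state into a benzylic C–H bond of an ortho 4-(benzyloxy)benzyl ether, a bond activated by the ether oxygen and the electron-rich aryl group. The closest known reaction is the dirhodium-carboxylate-catalysed intramolecular C–H insertion of 2-alkoxyaryl alpha-diazoketones to cis-2,3-disubstituted chroman-4-ones. The pyranone ring of unit B closes by 1,6-insertion, C3B bonding to the ether carbon five atoms away (C3B–C4B–C4aB–C8aB–O1B–C2B) while the hydrogen of that carbon passes to C3B. C2B is set by the catalyst's choice between the two diastereotopic benzylic hydrogens, with the aryl group turned away from the carboxylate wall so that the ring forms 2,3-cis, and C3B is set by the carbenoid face that the C–H bond approaches, steered by the chiral phthalimido-tert-leucinate pocket together with the resident C3A stereocentre. The step needs insertion to outrun 1,2-hydride shift from C3A, oxonium ylide formation and attack on the anisyl ring: the C3A–H bond lies alpha to the C4A ketone and is poorly hydridic, the ether oxygens are weak donors on an acyl-substituted ring, and bulky carboxylates at low temperature favour the activated benzylic C–H bond. Because the two ortho ethers are identical, insertion into either gives the same product and the other stays as a protecting group.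

Step 10
Reactants: 18 (2R,3S)-5,7-bis(benzyloxy)-3-{(2R,3R)-2-[4-(benzyloxy)phenyl]-5,7-bis[(4-benzyloxybenzyl)oxy]-4-oxochroman-3-yl}-2-(4-methoxyphenyl)chroman-4-one
Product: 19 sikokianin B
Conditions: H2 (1 atm), 10% Pd/C, THF/MeOH 1:1, rt
Reagents that add atoms: none
Why: Hydrogenolysis of benzylic C–O bonds, in which the five benzyl ethers are cleaved and the two resulting 4-hydroxybenzyl aryl ethers then lose 4-methylphenol, under neutral conditions that should neither reduce the hydrogen-bonded aryl ketones nor epimerise the base-labile cis centre C3B.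

Compound list
1 | 2,4,6-trihydroxyacetophenone | CC(=O)c1c(O)cc(O)cc1O | starting material
2 | benzyl bromide | BrCc1ccccc1 | starting material
3 | 1-[2,4-bis(benzyloxy)-6-hydroxyphenyl]ethan-1-one | CC(=O)c1c(O)cc(OCc2ccccc2)cc1OCc1ccccc1 | intermediate
4 | (E)-1-[2,4-bis(benzyloxy)-6-hydroxyphenyl]-3-(dimethylamino)prop-2-en-1-one (enaminone) | CN(C)/C=C/C(=O)c1c(O)cc(OCc2ccccc2)cc1OCc1ccccc1 | intermediate
5 | 5,7-bis(benzyloxy)-4H-chromen-4-one | O=c1ccoc2cc(OCc3ccccc3)cc(OCc3ccccc3)c12 | intermediate
6 | 4-methoxyphenylboronic acid | COc1ccc(B(O)O)cc1 | starting material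
7 | flavanone A, (2R)-5,7-bis(benzyloxy)-2-(4-methoxyphenyl)chroman-4-one | COc1ccc([C@@H]2Oc3cc(OCc4ccccc4)cc(OCc4ccccc4)c3C(=O)C2)cc1 | intermediate
8 | 4-(benzyloxy)benzyl chloride | ClCc1ccc(OCc2ccccc2)cc1 | starting material
9 | 1-{2,4-bis[(4-benzyloxybenzyl)oxy]-6-hydroxyphenyl}ethan-1-one | CC(=O)c1c(O)cc(OCc2ccc(OCc3ccccc3)cc2)cc1OCc1ccc(OCc2ccccc2)cc1 | intermediate
10 | 1-{2,4,6-tris[(4-benzyloxybenzyl)oxy]phenyl}ethan-1-one | CC(=O)c1c(OCc2ccc(OCc3ccccc3)cc2)cc(OCc2ccc(OCc3ccccc3)cc2)cc1OCc1ccc(OCc2ccccc2)cc1 | intermediate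
11 | trimethylsilyl enol ether of 10, trimethyl({1-[2,4,6-tris(4-benzyloxybenzyloxy)phenyl]ethenyl}oxy)silane | C=C(O[Si](C)(C)C)c1c(OCc2ccc(OCc3ccccc3)cc2)cc(OCc2ccc(OCc3ccccc3)cc2)cc1OCc1ccc(OCc2ccccc2)cc1 | intermediate
12 | 2-bromo-1-{2,4,6-tris[(4-benzyloxybenzyl)oxy]phenyl}ethan-1-one | BrCC(=O)c1c(OCc2ccc(OCc3ccccc3)cc2)cc(OCc2ccc(OCc3ccccc3)cc2)cc1OCc1ccc(OCc2ccccc2)cc1 | intermediate
13 | lithium enolate of flavanone A, lithium (2R)-5,7-bis(benzyloxy)-2-(4-methoxyphenyl)-2H-chromen-4-olate | COc1ccc([C@@H]2Oc3cc(OCc4ccccc4)cc(OCc4ccccc4)c3C([O-])=C2)cc1.[Li+] | intermediate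
14 | (2R,3S)-5,7-bis(benzyloxy)-2-(4-methoxyphenyl)-3-(2-oxo-2-{2,4,6-tris[(4-benzyloxybenzyl)oxy]phenyl}ethyl)chroman-4-one | COc1ccc([C@@H]2Oc3cc(OCc4ccccc4)cc(OCc4ccccc4)c3C(=O)[C@H]2CC(=O)c2c(OCc3ccc(OCc4ccccc4)cc3)cc(OCc3ccc(OCc4ccccc4)cc3)cc2OCc2ccc(OCc3ccccc3)cc2)cc1 | intermediate
15 | lithium (Z)-enolate of 14 at C3B=C4B | COc1ccc([C@@H]2Oc3cc(OCc4ccccc4)cc(OCc4ccccc4)c3C(=O)[C@H]2/C=C(\[O-])c2c(OCc3ccc(OCc4ccccc4)cc3)cc(OCc3ccc(OCc4ccccc4)cc3)cc2OCc2ccc(OCc3ccccc3)cc2)cc1.[Li+] | intermediate
16 | C3B-trifluoroacetyl derivative of 14, (2R,3S)-5,7-bis(benzyloxy)-2-(4-methoxyphenyl)-3-(4,4,4-trifluoro-1,3-dioxo-1-{2,4,6-tris[(4-benzyloxybenzyl)oxy]phenyl}butan-2-yl)chroman-4-one (C3B epimers and enol forms) | COc1ccc([C@@H]2Oc3cc(OCc4ccccc4)cc(OCc4ccccc4)c3C(=O)[C@H]2C(C(=O)C(F)(F)F)C(=O)c2c(OCc3ccc(OCc4ccccc4)cc3)cc(OCc3ccc(OCc4ccccc4)cc3)cc2OCc2ccc(OCc3ccccc3)cc2)cc1 | intermediate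
17 | (2R,3S)-5,7-bis(benzyloxy)-3-(1-diazo-2-oxo-2-{2,4,6-tris[(4-benzyloxybenzyl)oxy]phenyl}ethyl)-2-(4-methoxyphenyl)chroman-4-one | COc1ccc([C@@H]2Oc3cc(OCc4ccccc4)cc(OCc4ccccc4)c3C(=O)[C@H]2C(=[N+]=[N-])C(=O)c2c(OCc3ccc(OCc4ccccc4)cc3)cc(OCc3ccc(OCc4ccccc4)cc3)cc2OCc2ccc(OCc3ccccc3)cc2)cc1 | intermediate
18 | (2R,3S)-5,7-bis(benzyloxy)-3-{(2R,3R)-2-[4-(benzyloxy)phenyl]-5,7-bis[(4-benzyloxybenzyl)oxy]-4-oxochroman-3-yl}-2-(4-methoxyphenyl)chroman-4-one | COc1ccc([C@@H]2Oc3cc(OCc4ccccc4)cc(OCc4ccccc4)c3C(=O)[C@H]2[C@H]2C(=O)c3c(OCc4ccc(OCc5ccccc5)cc4)cc(OCc4ccc(OCc5ccccc5)cc4)cc3O[C@H]2c2ccc(OCc3ccccc3)cc2)cc1 | intermediate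
19 | sikokianin B, (2R,3S)-5,7-dihydroxy-3-[(2R,3R)-5,7-dihydroxy-2-(4-hydroxyphenyl)-4-oxochroman-3-yl]-2-(4-methoxyphenyl)chroman-4-one | COc1ccc([C@@H]2Oc3cc(O)cc(O)c3C(=O)[C@H]2[C@H]2C(=O)c3c(O)cc(O)cc3O[C@H]2c2ccc(O)cc2)cc1 | target

Total step count: 10. Longest linear sequence: 7 steps (steps 1, 2, 3, 7, 8, 9, 10; the branch through steps 4, 5, 6 is equally long).

Steps most likely to fail

Step 9. Migration of the C3A hydrogen to the carbenoid carbon may outrun insertion, the catalyst may fail to override the facial bias that C3A imposes, or the carbenoid may attack the nearby anisyl ring.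

Step 8. Deprotonation may occur at C3A in place of C3B, followed by beta-elimination of the aryloxide (opening of the pyranone ring of unit A) and loss of configuration at C2A and C3A; the product may also cyclise through its C4A enol onto the diazo group. The fallback goes from 14 to 17 without amide base. Condensation with tert-butoxybis(dimethylamino)methane (toluene, 70 °C) can give a stable product only at the methylene carbon C3B and would form the enaminone of the diketone F1. Tosyl azide in MeCN would then transfer the diazo group by cycloaddition and fragmentation with loss of the sulfonyl formamidine (deformylative Regitz-type transfer).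

Step 7. Proton transfer from the acidic bromoketone or from the product to the enolate, and ring opening of the enolate on warming, may stall conversion and erode C2A. The fallback replaces the polar alkylation by a radical one, from 7 to 14. Soft enolisation (TBSOTf, Et3N, CH2Cl2, 0 °C) would give the tert-butyldimethylsilyl enol ether of flavanone A F2. Visible-light photoredox coupling with 12 (fac-Ir(ppy)3 (trivalent iridium), 2,6-lutidine, MeCN, blue light) would generate the aroylmethyl radical, which adds to C3A opposite the aryl group. Oxidation of the alpha-silyloxy radical and loss of the silyl group would give 14.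

Further compounds
F1 | step 8 | (2R,3S)-5,7-bis(benzyloxy)-3-[3-(dimethylamino)-1-oxo-1-{2,4,6-tris[(4-benzyloxybenzyl)oxy]phenyl}prop-2-en-2-yl]-2-(4-methoxyphenyl)chroman-4-one (alkene geometry not defined) | COc1ccc([C@@H]2Oc3cc(OCc4ccccc4)cc(OCc4ccccc4)c3C(=O)[C@H]2C(=CN(C)C)C(=O)c2c(OCc3ccc(OCc4ccccc4)cc3)cc(OCc3ccc(OCc4ccccc4)cc3)cc2OCc2ccc(OCc3ccccc3)cc2)cc1
F2 | step 7 | (2R)-5,7-bis(benzyloxy)-4-[(tert-butyldimethylsilyl)oxy]-2-(4-methoxyphenyl)-2H-chromene | COc1ccc([C@@H]2Oc3cc(OCc4ccccc4)cc(OCc4ccccc4)c3C(O[Si](C)(C)C(C)(C)C)=C2)cc1
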